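4 questions stand below, and for midnight at −20 °C the reckoning comes down to one balance on the X charged.

all flasks: D 0.25 mM

| charge | X | temperature | remark | time |
|---|---|---|---|---|
| zeta | 0.25 M | −20 °C | run made earlier |  |
| midnight | 0.50 M | −20 °C |  | 25 d |
| winter | 0.50 M | −5 °C |  | 25 d |
| dawn | 0.50 M | 10 °C |  | 25 d |

zeta run (percent of the X charged)

| time / d | Z / % | L / % | Q / % |
|---|---|---|---|
| 0.208 | 7 | 0 | 0 |
| 0.417 | 14 | 3 | 2 |
| 0.625 | 18 | 4 | 5 |
| 1.25 | 34 | 9 | 10 |
| 2.50 | 44 | 10 | 16 |

(each reading ± 1.5 percentage points)

- percent here means X units held: one Q counts as two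
- the numbers in the tables scatter by 1.5 percentage points (one standard deviation)
- a reading or a percentage of Z counts all its forms, free or not
- the earlier runs do not show what temperature does; that part of a forecast is a guess

- the flask that comes out highest in share of Z in all that became Z or L or Q, or "all alike" when all lie within 1.5 percentage points (midnight / winter / dawn / all alike)
- share of Z in all that became Z or L or Q, midnight
- share of Z in all that became Z or L or Q, winter
- share of Z in all that became Z or L or Q, dawn

1. Zeta's last reading gives X a pseudo-first-order constant of 0.482 d⁻¹. Its half-life of 1.44 d is far shorter than midnight's 25 d, so the shares of midnight should sum to one: z + rz + q = 1, with z the share of Z and q that of Q.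
2. Here r = L/Z, an inverse selectivity factor, read in zeta as 0.227.
3. Q/Z climbs from 0.143 to 0.364 as Z accumulates, so take q = az². Since z is a fraction of the charge, a = G[X]₀, where G, the self-competition coefficient, reads 3.31 M⁻¹.
4. Midnight holds twice zeta's charge, so a = 1.65, and the balance gives z = 49.1%.
5. Turned round, for z to pass 0.5, a must lie below 1.55. Midnight's reckoned a stands 6.95% above that line, while zeta's last Q reading carries 1.5 percentage points on 16%, so the margin is thin.
6. In this balance, a warmer flask on top needs a smaller r or G when warm. The earlier runs do not show what temperature does, so this reckoning gives no warm number.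

The forecast chose midnight, with 59% (49% to 66%) for midnight, above this reckoning, 56% (43% to 67%) for winter and 53% (36% to 69%) for dawn, holding that “Warming usually erodes catalyst selectivity”.

The flasks give midnight as highest: 41.7% for midnight, 28.2% for winter and 15.6% for dawn.

    D + Z ⇌ E (K = 1.70 M⁻¹, k = 0.00500 M⁻¹ min⁻¹, Ea = 56.0 kJ mol⁻¹, ΔH = −10.0 kJ mol⁻¹)
    X + D → D + Z (k = 1.10 M⁻¹ min⁻¹, Ea = 38.0 kJ mol⁻¹)
    X → L (k = 4.60 × 10⁻⁵ min⁻¹, Ea = 96.0 kJ mol⁻¹)
    X + Z → Q (k = 6.40 × 10⁻⁴ M⁻¹ min⁻¹, Ea = 58.0 kJ mol⁻¹)
    (constants at −20 °C)

Midnight ends with G at 5.24 M⁻¹ against the 3.31 M⁻¹ read from zeta, and r at 0.306 against 0.227. The neighbour of dawn has D cut to 1.5 × 10⁻⁴ M, all else held. Dawn's end values, scaled inversely with D, give that neighbour r = 7.63 and G = 17.9 M⁻¹. The balance then gives z = 10.5%, and the neighbour itself ends at 10.2%.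

Readings and results were generated by integration with constants of no real substance; scatter was added.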